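In a one-step world substrate would become target point for point; here adduct stands between them, so it can peak.

- blue: substrate 0.15 M; gas 22 mM (held); run made earlier
- flask: substrate 0.30 M; gas 22 mM (held); time 10 d

blue run (percent of the substrate charged)

| time / h | adduct / % | target / % |
|---|---|---|
| 4.00 | 9.4 | 1.1 |
| 8.00 | 21.0 | 3.3 |
| 15.0 | 32.1 | 10.8 |
| 25.0 | 39.1 | 24.5 |
| 50.0 | 40.3 | 49.9 |

(each reading ± 1 percentage point)

- at the start none of the gas is in solution

- when, up to 10 d, the flask holds most adduct
- the amount of adduct, in percent of the substrate charged, at that time

The blue run gives me a ladder. First comes a start-up lag: substrate loses 10.5 % in the first 4.00 h, then a larger 14 percentage points in the next 4.00 h. Over the last span, substrate shows a pseudo-first-order half-life of 13.2 h. Target's gain per mean adduct over that span of the blue run reads as a longer half-life, 27.1 h; it is a net figure, with any way back inside it.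

Over that span the substrate lost in the blue run, divided by the target gained, reads 1.05. I carry this feed ratio ρ: adduct rises while ρ is above one and peaks where it equals one. The span before reads 1.51, so ρ drifts down, and a straight line through these readings crosses one at 1.64 d. The flask charges twice the substrate on the same gas, so I expect that crossing or later, and a peak near the blue reading of 40.3 %.

The forecast says 1.6 d (1.1 d to 2.3 d) and 47 % (41 % to 55 %), a higher peak than mine. Of the second step it says: “Doubling the charge should therefore slow it in percent terms.”

The flask holds most adduct at 1.99 d, with 38.2 %.

    adduct ⇌ target (K = 2.00, k = 8.10 × 10⁻⁴ min⁻¹)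
    gas ⇌ reagent, rate k2*(csat - [reagent]) (kL = 0.00970 min⁻¹)
    substrate + reagent ⇌ adduct (K = 610 M⁻¹, k = 0.0510 M⁻¹ min⁻¹)
    2 reagent → self-condensation product (k = 0.00430 M⁻¹ min⁻¹)

From 1.00 d to 1.99 d the flask gives ρ = 1.25, above one, like the blue run's 1.05. The neighbouring flask is the same charge read at 4.0 d. Between 1.99 d and that reading its substrate falls by 16 points while its target gains 20 points, which makes ρ = 0.784, below one. That neighbour holds 33.9 % of adduct at its reading, after a highest amount of 38.2 %.

The readings are calculated with constants of no real substance, noise included.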